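**Plan**
- Retrosynthesis: the two phenols are unmasked last (ring A O–CH3, and ring B C1–OH from C1–B). The skeleton is then cut in one operation at the ring B C2–O ether bond and the ring B C3–Br bond.
- Enabling feature: in ring B the ether carbon C2 and the brominated carbon C3 are neighbours, flanked by C1–O (carried as boron) and C4–Br. This is the footprint of an aryne across C2–C3 that takes oxygen at C2 and bromine at C3.
- Forward: both benzene rings are purchased. Ring B (boronate 1, hydroxyl on C3) is brominated at C4/C6, iodinated at C2 and triflated at C3. Step 4 joins the ring A phenoxide and a bromine to the aryne; C–B oxidation and O-demethylation finish.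
- No ring is formed and the target has no stereocentre, so no stereocontrol is needed.

Key step: step 4

Remarks on the chemistry:
- Ring B numbering: C1 is the carbon that ends as C–OH (boron-bearing up to step 5), C2 the ether carbon, C3, C4 and C6 the C–Br carbons, C5 the C–H. Ring A is the 5-bromo-2-hydroxyphenoxy ring. Bpin = 4,4,5,5-tetramethyl-1,3,2-dioxaborolan-2-yl.
- The aryne precursor carries iodide on C2 and triflate on C3. A single hydroxyl (on C3 of 1) then directs all three halogenations to its ortho and para carbons, and no metalation has to compete with the acidic C5–H between two bromines.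
- Assumption: 1 and 5 are purchasable.

**Step 1**
Reactants: 1 3-(4,4,5,5-tetramethyl-1,3,2-dioxaborolan-2-yl)phenol
Product: 2 2,4-dibromo-5-(4,4,5,5-tetramethyl-1,3,2-dioxaborolan-2-yl)phenol
Conditions: NBS (2.0 equiv), MeCN, −20 °C → rt
Reagents that add atoms: N-bromosuccinimide, O=C1CCC(=O)N1Br
Why: Hydroxyl-directed electrophilic aromatic bromination, in which the C3 hydroxyl activates C4 and C6 (its less hindered ortho and para carbons) as in the 4,6-dibromination of other meta-substituted phenols, while C2 is shielded between OH and Bpin and the boron-bearing C1 is meta to OH and so not prone to ipso attack.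

**Step 2**
Reactants: 2 2,4-dibromo-5-(4,4,5,5-tetramethyl-1,3,2-dioxaborolan-2-yl)phenol
Product: 3 4,6-dibromo-2-iodo-3-(4,4,5,5-tetramethyl-1,3,2-dioxaborolan-2-yl)phenol
Conditions: NIS (1.1 equiv), TFA (cat.), MeCN, 0 °C → rt
Reagents that add atoms: N-iodosuccinimide, O=C1CCC(=O)N1I
Why: Electrophilic aromatic iodination with acid-activated NIS at the only carbon still activated by the hydroxyl (C2, ortho to OH), so the site is fixed by the substrate and only the rate is at stake.

**Step 3**
Reactants: 3 4,6-dibromo-2-iodo-3-(4,4,5,5-tetramethyl-1,3,2-dioxaborolan-2-yl)phenol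
Product: 4 4,6-dibromo-2-iodo-3-(4,4,5,5-tetramethyl-1,3,2-dioxaborolan-2-yl)phenyl trifluoromethanesulfonate
Conditions: Tf2O, pyridine, CH2Cl2, −20 → 0 °C
Reagents that add atoms: trifluoromethanesulfonic anhydride, O=S(=O)(OS(=O)(=O)C(F)(F)F)C(F)(F)F
Why: O-Triflation of a phenol, routine also for 2,6-dihalophenols, under which the pinacol boronate and the aryl halides are inert.

**Step 4**
Reactants: 4 4,6-dibromo-2-iodo-3-(4,4,5,5-tetramethyl-1,3,2-dioxaborolan-2-yl)phenyl trifluoromethanesulfonate; 5 5-bromo-2-methoxyphenol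
Product: 10 2-[3,4,6-tribromo-2-(5-bromo-2-methoxyphenoxy)phenyl]-4,4,5,5-tetramethyl-1,3,2-dioxaborolane, via chloromagnesium phenoxide 6 (not isolated), via magnesiated triflate 7 (not isolated), via 3-boryl-4,6-dibromobenzyne 8 (not isolated), via arylmagnesium chloride 9 (not isolated)
Conditions: 5, i-PrMgCl·LiCl (2.5 equiv each), THF, 0 °C; then 4, Me3SiCH2MgCl (1.1 equiv), −78 → −40 °C; then BrCl2C–CCl2Br, −78 → 0 °C
Reagents that add atoms: 1,2-dibromo-1,1,2,2-tetrachloroethane, BrC(Cl)(Cl)C(Cl)(Cl)Br
Why: Proposed new method: Me3SiCH2MgCl exchanges the C2 iodine of 4 for magnesium, the magnesiated triflate 7 expels the C3 triflate at −78 °C to give aryne 8, phenoxide 6 adds through oxygen to C2, and the carbanion left on C3 is held as arylmagnesium 9 until the halophilic bromine donor turns it into the C3–Br bond. The closest known reaction type is the three-component aryne coupling in which a magnesium thiolate or amide adds to an aryne released from a 2-iodoaryl sulfonate and the resulting aryl Grignard is quenched with an electrophile; the extension is a phenoxide nucleophile on a 3-borylaryne with a bromine quench. No ring is closed and no stereocentre is formed. The selectivity needed is oxygen at C2 and not at C3: the C1 boryl group steers nucleophiles to the aryne carbon next to it (ortho addition is established for amines on 3-borylarynes, and prior O→B coordination would deliver the phenoxide to the same carbon), and the C4 bromine stabilises the charge developing on C3, so both flanking groups agree. Side reactions are held back by an excess of 6 (so that 9 does not add to further aryne), by a trigger Grignard that does not itself add to arynes, by keeping 9 at or below −40 °C (no loss of MgBrCl towards a second aryne), and by a bromine source that does not attack the surplus electron-rich phenoxide ring.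

**Step 5**
Reactants: 10 2-[3,4,6-tribromo-2-(5-bromo-2-methoxyphenoxy)phenyl]-4,4,5,5-tetramethyl-1,3,2-dioxaborolane
Product: 11 3,4,6-tribromo-2-(5-bromo-2-methoxyphenoxy)phenol
Conditions: H2O2 (30% aq), NaOH (aq), THF, 0 °C; then 1 M HCl
Reagents that add atoms: hydrogen peroxide, OO
Why: Oxidation of an arylboronic ester by hydroperoxide (boron-ate formation, then 1,2-aryl shift from boron to oxygen) replaces C1–B by C1–OH at the same carbon, and aryl bromides and both ethers are inert to cold basic peroxide.

**Step 6**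
Reactants: 11 3,4,6-tribromo-2-(5-bromo-2-methoxyphenoxy)phenol
Product: 12 3,4,6-tribromo-2-(5-bromo-2-hydroxyphenoxy)phenol
Conditions: BBr3 (3 equiv), CH2Cl2, −78 °C → rt; then H2O
Reagents that add atoms: none
Why: Lewis-acid cleavage of an aryl methyl ether with BBr3 (O-complexation, then bromide attack at the methyl group), under which the diaryl ether and the aryl bromides are stable.

**Compound list**
1 | 3-(4,4,5,5-tetramethyl-1,3,2-dioxaborolan-2-yl)phenol | CC1(C)OB(OC1(C)C)c1cccc(O)c1 | starting material
2 | 2,4-dibromo-5-(4,4,5,5-tetramethyl-1,3,2-dioxaborolan-2-yl)phenol | CC1(C)OB(OC1(C)C)c1cc(O)c(Br)cc1Br | intermediate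
3 | 4,6-dibromo-2-iodo-3-(4,4,5,5-tetramethyl-1,3,2-dioxaborolan-2-yl)phenol | CC1(C)OB(OC1(C)C)c1c(I)c(O)c(Br)cc1Br | intermediate
4 | 4,6-dibromo-2-iodo-3-(4,4,5,5-tetramethyl-1,3,2-dioxaborolan-2-yl)phenyl trifluoromethanesulfonate | CC1(C)OB(OC1(C)C)c1c(I)c(OS(=O)(=O)C(F)(F)F)c(Br)cc1Br | intermediate
5 | 5-bromo-2-methoxyphenol | COc1ccc(Br)cc1O | starting material
6 | chloromagnesium 5-bromo-2-methoxyphenoxide (LiCl present) | COc1ccc(Br)cc1O[Mg]Cl | intermediate
7 | [3,5-dibromo-2-(4,4,5,5-tetramethyl-1,3,2-dioxaborolan-2-yl)-6-(trifluoromethanesulfonyloxy)phenyl]magnesium chloride | CC1(C)OB(OC1(C)C)c1c([Mg]Cl)c(OS(=O)(=O)C(F)(F)F)c(Br)cc1Br | intermediate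
8 | 2-(4,6-dibromo-2,3-didehydrophenyl)-4,4,5,5-tetramethyl-1,3,2-dioxaborolane (3-boryl-4,6-dibromobenzyne) | CC1(C)OB(OC1(C)C)C1=C(Br)C=C(Br)C#C1 | intermediate
9 | [4,6-dibromo-2-(5-bromo-2-methoxyphenoxy)-3-(4,4,5,5-tetramethyl-1,3,2-dioxaborolan-2-yl)phenyl]magnesium chloride | COc1ccc(Br)cc1Oc1c(B2OC(C)(C)C(C)(C)O2)c(Br)cc(Br)c1[Mg]Cl | intermediate
10 | 2-[3,4,6-tribromo-2-(5-bromo-2-methoxyphenoxy)phenyl]-4,4,5,5-tetramethyl-1,3,2-dioxaborolane | COc1ccc(Br)cc1Oc1c(B2OC(C)(C)C(C)(C)O2)c(Br)cc(Br)c1Br | intermediate
11 | 3,4,6-tribromo-2-(5-bromo-2-methoxyphenoxy)phenol | COc1ccc(Br)cc1Oc1c(O)c(Br)cc(Br)c1Br | intermediate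
12 | 3,4,6-tribromo-2-(5-bromo-2-hydroxyphenoxy)phenol | Oc1ccc(Br)cc1Oc1c(O)c(Br)cc(Br)c1Br | target

Total step count: 6. Longest linear sequence: 6 steps (1 → 12); 5 enters as purchased in step 4.

**Steps most likely to fail**

1. Step 4. The magnesium phenoxide may add to the aryne too slowly or through its ortho carbon instead of oxygen. The intermediate aryl Grignard may also be protonated, add to further aryne, or lose MgBrCl before it is brominated. The fallback uses only known reactions; it sets out from 5 and returns at 11. Nucleophilic aromatic substitution of 5 on 3-bromo-2-fluorobenzaldehyde (O=Cc1cccc(Br)c1F; K2CO3, DMF, heat), with fluoride activated by the ortho aldehyde, should give 3-bromo-2-(5-bromo-2-methoxyphenoxy)benzaldehyde F1. Baeyer–Villiger oxidation (mCPBA, CH2Cl2) should give 3-bromo-2-(5-bromo-2-methoxyphenoxy)phenyl formate F2, and methanolysis (K2CO3, MeOH) 3-bromo-2-(5-bromo-2-methoxyphenoxy)phenol F3. Bromination of F3 with NBS (2 equiv, low temperature) at the ortho and para carbons of the new hydroxyl (C6 and C4) then gives 11; the free phenol ring should react well before ring A.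

2. Step 2. Electrophilic attack at the carbon wedged between hydroxyl and boronate may be slow, so that iodination stalls or cleavage of the C–B bond and oxidation of the phenol take over. The fallback sets out from 2 and returns at 3. A small nitrogen electrophile is placed on C2 first and the iodine is brought in later as iodide. Ortho-nitration of 2 (t-BuONO, THF) should give 4,6-dibromo-2-nitro-3-(4,4,5,5-tetramethyl-1,3,2-dioxaborolan-2-yl)phenol F4. Reduction (Fe powder, NH4Cl, EtOH/H2O) should give 2-amino-4,6-dibromo-3-(4,4,5,5-tetramethyl-1,3,2-dioxaborolan-2-yl)phenol F5. Diazotisation (NaNO2, p-TsOH, MeCN/H2O) gives 3,5-dibromo-2-hydroxy-6-(4,4,5,5-tetramethyl-1,3,2-dioxaborolan-2-yl)benzenediazonium 4-methylbenzenesulfonate F6, which with KI in the same pot (Sandmeyer-type iodination) gives 3.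

3. Step 1. Bromination may run on to the third activated carbon (C2) or replace boron by ipso attack, so that the dibromide is not obtained cleanly. The fallback sets out from 1 and returns at 2. Boron is carried through the halogenation as its tetracoordinate N-methyliminodiacetic acid (MIDA) ester, which has no vacant orbital on boron and shields C2 more strongly. Transesterification of 1 with methylboronic acid (the volatile methyl pinacol boronate is evaporated) should give (3-hydroxyphenyl)boronic acid F7. Condensation with N-methyliminodiacetic acid (DMSO/toluene, azeotropic removal of water) should give 2-(3-hydroxyphenyl)-6-methyl-1,3,6,2-dioxazaborocane-4,8-dione F8. NBS (2 equiv, MeCN) should give 2-(2,4-dibromo-5-hydroxyphenyl)-6-methyl-1,3,6,2-dioxazaborocane-4,8-dione F9. Ligand exchange with pinacol (NaHCO3, MeOH, 45 °C) returns 2.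

**Further compounds**
F1 | step 4 | 3-bromo-2-(5-bromo-2-methoxyphenoxy)benzaldehyde | COc1ccc(Br)cc1Oc1c(C=O)cccc1Br
F2 | step 4 | 3-bromo-2-(5-bromo-2-methoxyphenoxy)phenyl formate | COc1ccc(Br)cc1Oc1c(OC=O)cccc1Br
F3 | step 4 | 3-bromo-2-(5-bromo-2-methoxyphenoxy)phenol | COc1ccc(Br)cc1Oc1c(O)cccc1Br
F4 | step 2 | 4,6-dibromo-2-nitro-3-(4,4,5,5-tetramethyl-1,3,2-dioxaborolan-2-yl)phenol | CC1(C)OB(OC1(C)C)c1c([N+](=O)[O-])c(O)c(Br)cc1Br
F5 | step 2 | 2-amino-4,6-dibromo-3-(4,4,5,5-tetramethyl-1,3,2-dioxaborolan-2-yl)phenol | CC1(C)OB(OC1(C)C)c1c(N)c(O)c(Br)cc1Br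
F6 | step 2 | 3,5-dibromo-2-hydroxy-6-(4,4,5,5-tetramethyl-1,3,2-dioxaborolan-2-yl)benzenediazonium 4-methylbenzenesulfonate | CC1(C)OB(OC1(C)C)c1c([N+]#N)c(O)c(Br)cc1Br.Cc1ccc(S(=O)(=O)[O-])cc1
F7 | step 1 | (3-hydroxyphenyl)boronic acid | OB(O)c1cccc(O)c1
F8 | step 1 | 2-(3-hydroxyphenyl)-6-methyl-1,3,6,2-dioxazaborocane-4,8-dione | CN1CC(=O)OB(OC(=O)C1)c1cccc(O)c1
F9 | step 1 | 2-(2,4-dibromo-5-hydroxyphenyl)-6-methyl-1,3,6,2-dioxazaborocane-4,8-dione | CN1CC(=O)OB(OC(=O)C1)c1cc(O)c(Br)cc1Br
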